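**Retrosynthetic overview** (friedelane numbering; primed atoms belong to the lower, tingenone-derived half)

1. Last ring: ring B of the upper half (C5–C6–C7–C8–C9–C10) is cut at C9–C10 and C7=C8, giving aryl bromide 10 (lower pentacycle + dioxane + ring A, with acetyl on C5 and Br on C10) and enol silane 19 (rings C, D, E).
2. Enabling feature: ring B is an aryl-conjugated cyclohexenone in which C9 is α to the C8 carbonyl carbon (enolate carbon for arylation by C10) and C7=C8 is the aldol-condensation retron of a C5 acetyl group and a C8 ketone. C8 lies between quaternary C9 and C14, so it can be enolised only toward C9 before the coupling and not at all after it.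
3. 10 comes from a hetero-Diels–Alder reaction of ortho-quinone 8 (made from 2-bromoisovanillin) with the C3'=C4' enol of tingenone 7, which forms the dioxane ring.
4. 19 comes from tingenone 7: ozonolytic excision of rings A/B (C8 ketone, C9 carboxyl), then ring E work (enol triflate, enoate, β-epoxide, 1,2-ester shift to set C20), then decarboxylative silyl transfer.
5. Ring order: rings C–E and the lower pentacycle are taken from tingenone; arene ring A; dioxane ring (step 6); ring B last (step 16); then desilylation.

Key step: step 16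

Remark: tingenone 7 is taken as a purchasable, enantiopure natural product (offered by natural-product suppliers) and serves both as the lower half and as the source of rings C–E of the upper half.

**Step 1**
Reactants: 1 2-bromo-3-hydroxy-4-methoxybenzaldehyde
Product: 2 3-hydroxy-4-methoxy-2-methylbenzaldehyde
Conditions: MeB(OH)2, Pd(OAc)2, SPhos, K3PO4, toluene/H2O, 100 °C
Reagents that add atoms: methylboronic acid CB(O)O
Why: Suzuki–Miyaura methylation of the aryl bromide with a biarylphosphine catalyst that tolerates the ortho phenoxide and the aldehyde.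

**Step 2**
Reactants: 2 3-hydroxy-4-methoxy-2-methylbenzaldehyde
Product: 3 6-bromo-3-hydroxy-4-methoxy-2-methylbenzaldehyde
Conditions: NBS, MeCN, 0 °C
Reagents that add atoms: N-bromosuccinimide O=C1CCC(=O)N1Br
Why: Electrophilic aromatic bromination directed para by the free phenol, whose two ortho positions are blocked by methyl and methoxy, so bromine should enter next to the formyl group.

**Step 3**
Reactants: 3 6-bromo-3-hydroxy-4-methoxy-2-methylbenzaldehyde
Product: 4 (±)-1-(6-bromo-3-hydroxy-4-methoxy-2-methylphenyl)ethan-1-ol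
Conditions: MeMgBr (2.5 equiv), THF, 0 °C; then 1 M HCl
Reagents that add atoms: methylmagnesium bromide C[Mg]Br
Why: Grignard addition to the aldehyde after deprotonation of the phenol; the carbinol centre forms as a racemate and is removed in step 4.

**Step 4**
Reactants: 4 (±)-1-(6-bromo-3-hydroxy-4-methoxy-2-methylphenyl)ethan-1-ol
Product: 5 1-(6-bromo-3-hydroxy-4-methoxy-2-methylphenyl)ethan-1-one
Conditions: activated MnO2, CH2Cl2, rt
Reagents that add atoms: none
Why: MnO2 oxidation of a benzylic alcohol, which should leave the phenol and the aryl bromide untouched.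

**Step 5**
Reactants: 5 1-(6-bromo-3-hydroxy-4-methoxy-2-methylphenyl)ethan-1-one
Product: 6 1-(6-bromo-3,4-dihydroxy-2-methylphenyl)ethan-1-one
Conditions: BBr3, CH2Cl2, −78 → 0 °C; then H2O
Reagents that add atoms: none
Why: Lewis-acid cleavage of the aryl methyl ether to the catechol, tolerated by the aryl ketone and the bromide.

**Step 6**
Reactants: 6 1-(6-bromo-3,4-dihydroxy-2-methylphenyl)ethan-1-one; 7 tingenone
Product: 9 cis-benzodioxane cycloadduct of tingenone (arene: 4-methyl; 5-acetyl; 10-bromo), via ortho-quinone 8 (not isolated)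
Conditions: Ag2O, Na2SO4, CH2Cl2, 0 °C, filter; then 7, CH2Cl2, rt, dark
Reagents that add atoms: none
Why: Inverse-electron-demand hetero-Diels–Alder reaction of the quinone O=C–C=O unit with the C3'=C4' enol of tingenone (the construction known for celastroid dimers), in which nucleophilic C4' should bond to the quinone oxygen ortho to the aryl methyl because the phenoxide developing on the other oxygen is para to the acetyl group, and the quinone should add suprafacially to the α face, opposite the axial C9' methyl, setting C3' (OH β) and C4' (CH3 β).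

**Step 7**
Reactants: 9 cis-benzodioxane cycloadduct
Product: 10 tert-butyldimethylsilyl ketal of 9 (C3'-OTBS)
Conditions: TBSOTf, 2,6-lutidine, CH2Cl2, −78 → 0 °C
Reagents that add atoms: tert-butyldimethylsilyl triflate CC(C)(C)[Si](C)(C)OS(=O)(=O)C(F)(F)F
Why: Silylation of the tertiary hemiketal hydroxyl locks the dioxane ring as a silyl ketal and removes the only acidic O–H before the enolate chemistry.

**Step 8**
Reactants: 7 tingenone
Product: 11 ring C–E keto acid (8,21-dioxo; 9α-carboxylic acid; 9β,13α,14β,17β,20β-pentamethyl; 18β-H)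
Conditions: O3, CH2Cl2/MeOH, −78 °C; then H2O2, aq. NaHCO3, 0 °C → rt; acidify at 0 °C
Reagents that add atoms: ozone [O-][O+]=O; hydrogen peroxide OO
Why: Exhaustive ozonolysis of the four ring A/B double bonds with oxidative work-up cleaves C7=C8 to the C8 ketone and degrades the remaining C10–C5–C4 tricarbonyl chain to the C9 carboxylic acid, leaving C9 and the ring C–E stereocentres untouched (the β-keto acid is kept cold).

**Step 9**
Reactants: 11 ring C–E keto acid
Product: 12 benzyl ester of 11
Conditions: BnBr, K2CO3, DMF, 0 °C → rt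
Reagents that add atoms: benzyl bromide BrCc1ccccc1
Why: Carboxylate O-alkylation; the ester keeps C9 quaternary, so the C8 ketone cannot enolise during the ring E steps.

**Step 10**
Reactants: 12 benzyl ester
Product: 13 C20=C21 enol triflate (21-OTf)
Conditions: Tf2O, 2,6-di-tert-butyl-4-methylpyridine, CH2Cl2, 0 °C → rt
Reagents that add atoms: trifluoromethanesulfonic anhydride O=S(=O)(OS(=O)(=O)C(F)(F)F)C(F)(F)F
Why: Enol triflate formation through the O-sulfonylated carbenium ion, which should lose a proton toward the more substituted C20=C21 alkene, while the C8 ketone has no α-hydrogen.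

**Step 11**
Reactants: 13 enol triflate
Product: 14 methyl C20=C21 ene-21-carboxylate
Conditions: Pd(OAc)2, dppf, CO (1 atm), MeOH, Et3N, DMF, 60 °C
Reagents that add atoms: carbon monoxide [C-]#[O+]; methanol CO
Why: Palladium-catalysed methoxycarbonylation of a vinyl triflate.

**Step 12**
Reactants: 14 enoate
Product: 15 20β,21β-epoxide (glycidic ester; 20-CH3 α, 21-CO2Me α)
Conditions: dimethyldioxirane, acetone/CH2Cl2, 0 °C → rt
Reagents that add atoms: dimethyldioxirane CC1(C)OO1
Why: Dioxirane epoxidation of the tetrasubstituted enoate from the convex β face of the cis-fused D/E system (the α face is shielded by ring D through the axial C17–C16 bond), setting C20 and C21.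

**Step 13**
Reactants: 15 glycidic ester
Product: 16 β-keto ester (21-oxo; 20α-CO2Me; 20β-CH3; 9-CO2Bn)
Conditions: BF3·OEt2 (0.3 equiv), CH2Cl2, −78 → 0 °C
Reagents that add atoms: none
Why: Lewis-acid rearrangement of a glycidic ester, in which ionisation at tertiary C20 and the stereospecific 1,2-shift of the antiperiplanar methoxycarbonyl group, anti to the departing β oxygen, should place CO2Me on the α face of C20 (methyl β) and turn C21 into the ketone.

**Step 14**
Reactants: 16 β-keto ester benzyl ester
Product: 17 β-keto acid (9α-CO2H)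
Conditions: H2 (1 atm), 10% Pd/C, EtOAc, rt
Reagents that add atoms: none
Why: Hydrogenolysis of the benzyl ester; the acid is used at once without heating.

**Step 15**
Reactants: 17 β-keto acid
Product: 19 C8 trimethylsilyl enol ether (C8=C9) of the ring C–E keto ester, via trimethylsilyl ester 18 (not isolated)
Conditions: N,O-bis(trimethylsilyl)acetamide, toluene, rt; then 110 °C
Reagents that add atoms: N,O-bis(trimethylsilyl)acetamide CC(=N[Si](C)(C)C)O[Si](C)(C)C
Why: O-silylation followed by thermal decarboxylation of the trimethylsilyl β-keto carboxylate, with 1,5-transfer of silicon to the C8 oxygen through a six-membered transition state (the silyl counterpart of β-keto acid decarboxylation), should give the C8=C9 enol silane regiospecifically without enolising the ring E ketone.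

**Step 16**
Reactants: 10 aryl bromide silyl ketal; 19 C8 trimethylsilyl enol ether
Product: 22 silyl ketal of the target, via arylated diketone 20 (not isolated), via aldol adduct 21 (not isolated)
Conditions: Pd2(dba)3, P(t-Bu)3, Bu3SnF, CsF, toluene, 85 °C; then KOt-Bu, t-BuOH, 4 Å MS, 50 °C
Reagents that add atoms: none
Why: Fluoride (CsF with Bu3SnF as shuttle) converts 19 into its tin enolate without proton transfer, zerovalent palladium inserts into the C10–Br bond of 10, and transmetalation with C–C reductive elimination joins C9 to C10 (20); KOt-Bu then enolises the acetyl group, C7 adds to the C8 ketone (21) and E1cB loss of water gives the C7=C8 enone. The closest known reaction type is the palladium-catalysed α-arylation of ketone trimethylsilyl enol ethers under tin fluoride/CsF activation, which also builds quaternary α-carbons, followed by an intramolecular aldol condensation, together an arylation–condensation annulation to a 4,4-disubstituted naphthalen-1(4H)-one. Ring B (C5, C6, C7, C8, C9, C10) is the only ring formed and closes through the C7–C8 bond in a 6-(enolendo)-exo-trig aldol addition after the intermolecular C9–C10 coupling. C9 is set in the arylation: the aryl group should be delivered to the α face of the planar C8=C9 enolate because the β face is blocked by the axial C14 β-methyl group in 1,3-relation across C8, leaving the C9 methyl β. The step needs arylation only at C9 and condensation only between the acetyl group and C8; this is secured by the regiodefined enol silane (C14 is quaternary and no base is present in the first stage), by the absence of α-hydrogens on C8 after arylation so that only C7 can attack and water can be lost only toward C7, and by the silyl ketal, which keeps the dioxane ring closed. In one operation the step joins a C21 and a C37 fragment, forms two C–C bonds, sets the quaternary C9 and installs the 6-oxo-7-ene unit.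

**Step 17**
Reactants: 22 silyl ketal of the target
Product: 23 target CNP0172265.1
Conditions: HF·pyridine, pyridine, THF, 0 °C → rt
Reagents that add atoms: none
Why: Fluoride cleavage of the silyl ketal should return the hemiketal, whose configuration is held by the cis-fused dioxane ring.

**Compound list**

1 | 2-bromo-3-hydroxy-4-methoxybenzaldehyde (2-bromoisovanillin) | O=Cc1ccc(OC)c(O)c1Br | starting material
2 | 3-hydroxy-4-methoxy-2-methylbenzaldehyde | O=Cc1ccc(OC)c(O)c1C | intermediate
3 | 6-bromo-3-hydroxy-4-methoxy-2-methylbenzaldehyde | O=Cc1c(Br)cc(OC)c(O)c1C | intermediate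
4 | (±)-1-(6-bromo-3-hydroxy-4-methoxy-2-methylphenyl)ethan-1-ol | CC(O)c1c(Br)cc(OC)c(O)c1C | intermediate
5 | 1-(6-bromo-3-hydroxy-4-methoxy-2-methylphenyl)ethan-1-one | CC(=O)c1c(Br)cc(OC)c(O)c1C | intermediate
6 | 1-(6-bromo-3,4-dihydroxy-2-methylphenyl)ethan-1-one | CC(=O)c1c(Br)cc(O)c(O)c1C | intermediate
7 | tingenone (natural enantiomer; 9β,13α,14β,17β,20β-methyls, 18β-H) | CC1=C(O)C(=O)C=C2C1=CC=C3[C@@]2(C)CC[C@@]4(C)[C@@H]5C[C@@H](C)C(=O)C[C@]5(C)CC[C@]34C | starting material
8 | 4-acetyl-5-bromo-3-methylcyclohexa-3,5-diene-1,2-dione | CC(=O)C1=C(C)C(=O)C(=O)C=C1Br | intermediate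
9 | tingenone cis-fused at C3'/C4' to a 1,4-benzodioxane (both ring oxygens α; C3'-OH β; C4'-CH3 β; C4'-O on the arene oxygen ortho to the aryl methyl); arene carries 4-methyl, 5-acetyl, 10-bromo | CC(=O)c1c(Br)cc2c(c1C)O[C@@]3(C)C4=CC=C5[C@@](C)(CC[C@@]6(C)[C@@H]7C[C@@H](C)C(=O)C[C@]7(C)CC[C@]56C)C4=CC(=O)[C@@]3(O)O2 | intermediate
10 | C3'-O-tert-butyldimethylsilyl ketal of 9 | CC(=O)c1c(Br)cc2c(c1C)O[C@@]3(C)C4=CC=C5[C@@](C)(CC[C@@]6(C)[C@@H]7C[C@@H](C)C(=O)C[C@]7(C)CC[C@]56C)C4=CC(=O)[C@@]3(O[Si](C)(C)C(C)(C)C)O2 | intermediate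
11 | ring C–E keto acid: 8,21-dioxo, 9α-CO2H, 9β,13α,14β,17β,20β-pentamethyl, 18β-H | O=C1[C@](C)(C(=O)O)CC[C@@]2(C)[C@@H]3C[C@@H](C)C(=O)C[C@]3(C)CC[C@]12C | intermediate
12 | benzyl ester of 11 | O=C1[C@](C)(C(=O)OCc2ccccc2)CC[C@@]3(C)[C@@H]4C[C@@H](C)C(=O)C[C@]4(C)CC[C@]13C | intermediate
13 | C20=C21 enol triflate of 12 | O=C1[C@](C)(C(=O)OCc2ccccc2)CC[C@@]3(C)[C@@H]4CC(C)=C(OS(=O)(=O)C(F)(F)F)C[C@]4(C)CC[C@]13C | intermediate
14 | methyl C20=C21 ene-21-carboxylate (9-CO2Bn, 8-oxo) | O=C1[C@](C)(C(=O)OCc2ccccc2)CC[C@@]3(C)[C@@H]4CC(C)=C(C(=O)OC)C[C@]4(C)CC[C@]13C | intermediate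
15 | 20β,21β-epoxide of 14 (20-CH3 α, 21-CO2Me α) | O=C1[C@](C)(C(=O)OCc2ccccc2)CC[C@@]3(C)[C@@H]4C[C@@]5(C)O[C@@]5(C(=O)OC)C[C@]4(C)CC[C@]13C | intermediate
16 | 21-oxo 20α-methoxycarbonyl 20β-methyl benzyl ester | O=C1[C@](C)(C(=O)OCc2ccccc2)CC[C@@]3(C)[C@@H]4C[C@](C)(C(=O)OC)C(=O)C[C@]4(C)CC[C@]13C | intermediate
17 | 9α-carboxylic acid from 16 | O=C1[C@](C)(C(=O)O)CC[C@@]2(C)[C@@H]3C[C@](C)(C(=O)OC)C(=O)C[C@]3(C)CC[C@]12C | intermediate
18 | trimethylsilyl ester of 17 | O=C1[C@](C)(C(=O)O[Si](C)(C)C)CC[C@@]2(C)[C@@H]3C[C@](C)(C(=O)OC)C(=O)C[C@]3(C)CC[C@]12C | intermediate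
19 | C8 trimethylsilyl enol ether (C8=C9) of the ring C–E 21-oxo 20α-methyl ester | C[Si](C)(C)OC1=C(C)CC[C@@]2(C)[C@@H]3C[C@](C)(C(=O)OC)C(=O)C[C@]3(C)CC[C@]12C | intermediate
20 | C9-arylated diketone: ring B open, C5 acetyl, C8 ketone, aryl on C9 α, silyl ketal | COC(=O)[C@@]1(C)C[C@@H]2[C@@](C)(CC[C@]3(C)C(=O)[C@](C)(c4cc5c(c(C)c4C(C)=O)O[C@@]6(C)C7=CC=C8[C@@](C)(CC[C@@]9(C)[C@@H]%10C[C@@H](C)C(=O)C[C@]%10(C)CC[C@]89C)C7=CC(=O)[C@@]6(O[Si](C)(C)C(C)(C)C)O5)CC[C@@]23C)CC1=O | intermediate
21 | aldol adduct: ring B closed, C8 tertiary alcohol (C8 configuration not defined, either epimer dehydrates), C7 methylene | COC(=O)[C@@]1(C)C[C@@H]2[C@@](C)(CC[C@]3(C)C4(O)CC(=O)c5c(cc6c(c5C)O[C@@]5(C)C7=CC=C8[C@@](C)(CC[C@@]9(C)[C@@H]%10C[C@@H](C)C(=O)C[C@]%10(C)CC[C@]89C)C7=CC(=O)[C@@]5(O[Si](C)(C)C(C)(C)C)O6)[C@]4(C)CC[C@@]23C)CC1=O | intermediate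
22 | C3'-O-tert-butyldimethylsilyl ketal of the target | COC(=O)[C@@]1(C)C[C@@H]2[C@@](C)(CC[C@]3(C)C4=CC(=O)c5c(cc6c(c5C)O[C@@]5(C)C7=CC=C8[C@@](C)(CC[C@@]9(C)[C@@H]%10C[C@@H](C)C(=O)C[C@]%10(C)CC[C@]89C)C7=CC(=O)[C@@]5(O[Si](C)(C)C(C)(C)C)O6)[C@]4(C)CC[C@@]23C)CC1=O | intermediate
23 | CNP0172265.1 | COC(=O)[C@@]1(C)C[C@@H]2[C@@](C)(CC[C@]3(C)C4=CC(=O)c5c(cc6c(c5C)O[C@@]5(C)C7=CC=C8[C@@](C)(CC[C@@]9(C)[C@@H]%10C[C@@H](C)C(=O)C[C@]%10(C)CC[C@]89C)C7=CC(=O)[C@@]5(O)O6)[C@]4(C)CC[C@@]23C)CC1=O | target

**Total step count:** 17.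
**Longest linear sequence:** 10 steps (7 → 11 → 12 → 13 → 14 → 15 → 16 → 17 → 19 → 22 → 23; steps 8–17).

**Steps most likely to fail**

1. Step 16. Reductive elimination at the congested C9 (a tetrasubstituted enolate beside quaternary C14, meeting an ortho-substituted aryl–palladium species on a large fragment) may be slower than protonolysis or β-hydride elimination of the enolate and reduction of the bromide. In the second stage, alkoxide or hydroxide may open the ring E β-keto ester or epimerise C20' before the hindered C8 ketone condenses. The fallback sets out from 6, 19 and 7 and comes back at 20. Catechol 6 is benzylated (BnBr, K2CO3, DMF) to 1-[3,4-bis(benzyloxy)-6-bromo-2-methylphenyl]ethan-1-one F1, a small and robust aryl bromide on which forcing conditions and excess reagent are affordable. F1 is coupled with 19 under the first-stage conditions of step 16 to give the C9-arylated ring C–E diketone bis(benzyl ether) F2. Hydrogenolysis (H2, Pd/C, EtOAc) gives the catechol F3, and Ag2O oxidation gives the ortho-quinone F4, which is combined at once with tingenone 7 as in step 6 to give the ring-B-open dimer with free hemiketal F5. Silylation (TBSOTf, 2,6-lutidine) gives 20, now isolated, which is closed to 22 with KOt-Bu alone. The C9–aryl bond is thus made before the dioxane, and ring B is still the last ring closed.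

2. Step 6. The electron-poor quinone may decompose or exchange protons and electrons with the acidic enol faster than it cycloadds, and the cycloaddition may run with poor regio- or facial selectivity. The fallback sets out from 7 and comes back at 10. Tingenone is converted (TBSCl, imidazole, DMF) into tingenone 3-O-tert-butyldimethylsilyl enol ether F6, a non-acidic and more electron-rich dienophile that should react with freshly made 8 in a polar, C4'-first cycloaddition of the Mukaiyama type. This gives the silyl ketal 10 directly and makes step 7 unnecessary.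

3. Step 10. Loss of a C22 proton from the O-sulfonylated intermediate would give the C21=C22 triflate and carry the wrong alkene into the ester-shift sequence. The fallback sets out from 12 and comes back at 13. Ketone 12 is silylated under equilibrating conditions (TMSCl, NaI, Et3N, MeCN) to the more substituted C20=C21 trimethylsilyl enol ether of 12 F7, which is purified and then converted with CsF and PhNTf2 in DME into 13 with the alkene position fixed.

**Further compounds**

F1 | step 16 | 1-[3,4-bis(benzyloxy)-6-bromo-2-methylphenyl]ethan-1-one | CC(=O)c1c(Br)cc(OCc2ccccc2)c(OCc2ccccc2)c1C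
F2 | step 16 | C9-arylated ring C–E diketone bis(benzyl ether) (aryl α on C9) | COC(=O)[C@@]1(C)C[C@@H]2[C@@](C)(CC[C@]3(C)C(=O)[C@](C)(c4cc(OCc5ccccc5)c(OCc5ccccc5)c(C)c4C(C)=O)CC[C@@]23C)CC1=O
F3 | step 16 | catechol from F2 | COC(=O)[C@@]1(C)C[C@@H]2[C@@](C)(CC[C@]3(C)C(=O)[C@](C)(c4cc(O)c(O)c(C)c4C(C)=O)CC[C@@]23C)CC1=O
F4 | step 16 | ortho-quinone from F3 | COC(=O)[C@@]1(C)C[C@@H]2[C@@](C)(CC[C@]3(C)C(=O)[C@](C)(C4=CC(=O)C(=O)C(C)=C4C(C)=O)CC[C@@]23C)CC1=O
F5 | step 16 | ring-B-open dimer with free hemiketal | COC(=O)[C@@]1(C)C[C@@H]2[C@@](C)(CC[C@]3(C)C(=O)[C@](C)(c4cc5c(c(C)c4C(C)=O)O[C@@]6(C)C7=CC=C8[C@@](C)(CC[C@@]9(C)[C@@H]%10C[C@@H](C)C(=O)C[C@]%10(C)CC[C@]89C)C7=CC(=O)[C@@]6(O)O5)CC[C@@]23C)CC1=O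
F6 | step 6 | tingenone 3-O-tert-butyldimethylsilyl enol ether | CC1=C(O[Si](C)(C)C(C)(C)C)C(=O)C=C2C1=CC=C3[C@@]2(C)CC[C@@]4(C)[C@@H]5C[C@@H](C)C(=O)C[C@]5(C)CC[C@]34C
F7 | step 10 | C20=C21 trimethylsilyl enol ether of 12 | O=C1[C@](C)(C(=O)OCc2ccccc2)CC[C@@]3(C)[C@@H]4CC(C)=C(O[Si](C)(C)C)C[C@]4(C)CC[C@]13C
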